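The earlier runs and the new flask come from a simulation with constants of no real substance, noise included.

Slowness late in a run is paid for at the charge: you charge coupling partner once, but the rate at a fixed conversion feels what is left of it.

| setting | noon | dusk | dawn | flask |
|---|---|---|---|---|
| substrate | 0.70 M | 0.70 M | 0.70 M | 0.70 M |
| coupling partner | 0.32 M | 0.47 M | 0.63 M | 0.630 M |
| catalyst | 0.45 mM | 0.45 mM | 0.68 mM | 0.45 mM |
| added ligand | 0.29 mM | 0.29 mM | 0.29 mM | 0.29 mM |
| remark | run made earlier | run made earlier | run made earlier |  |

- noon (time / h: product / %): 0.833: 6.3; 1.33: 9.8; 2.50: 19.3; 5.00: 25.9; 10.0: 32.9
- dusk (time / h: product / %): 2.00: 19.6; 4.00: 30.6; 6.00: 38.5; 8.00: 45.3; 10.0: 47.0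
- dawn (time / h: product / %): 2.00: 34.1; 4.00: 50.8; 6.00: 59.9; 8.00: 63.4; 10.0: 68.5

(scatter of a reading: 1 percentage point)

* apparent order in coupling partner when 50% of the substrate are converted (percent change of the rate of making product for one percent more coupling partner charged)



Assume that each product uses one substrate and one coupling partner. Then define the leverage G, the charge of coupling partner divided by what remains of it at the asked conversion, 2.25 in this flask. One percent more charge raises the remaining coupling partner by G percent, so, with the substrate and the state of the catalyst at that conversion held fixed, the apparent order is G times the local order in coupling partner.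

Now turn the question round. With the same things held fixed, an apparent order equal to the local order needs G of one, which means nothing used by that conversion. The symmetric charge, with coupling partner equal to substrate, is the zero of a second scale, with G of 2.00. This flask charges less coupling partner than substrate, which makes it the limiting reagent, and it has used 55.6% of its charge at the mark, so G stands above the symmetric value.

The readings lean the same way. From 5.00 h to 10.0 h the noon run makes 0.0140 h⁻¹ of its substrate charge. The dusk run, further along, makes 0.0395 h⁻¹ from 4.00 h to 6.00 h. Against the two charges that reads as a rough order of 2.70. Taking a local order of one, I reckon 2.25, and this reading suggests that may fall short.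

The forecast also saw that the depletion “amplifies the true order”, but it said 2, which is lower than my figure.

The flask gives 2.6.

    substrate + coupling partner + catalyst → catalyst + product (k = 0.200 M⁻² s⁻¹)
    catalyst + added ligand ⇌ idle complex (K = 5500 M⁻¹, k = 0.0980 M⁻¹ s⁻¹)

That is 1.14 times G. In this flask the turning of substrate, coupling partner and catalyst into product ran from the start, with half of its turnover up to 12.0 h done by 2.52 h, and coupling partner stood at 46.0% of its charge at 6.00 h. Meanwhile catalyst and added ligand went into idle complex, which held 10.2% of the catalyst at 1.20 h and 29.3% at 6.00 h. A flask with twice the catalyst keeps these charges of substrate and coupling partner, so its G stays 2.25, and the factor on its rate is 2.39.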